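## Structural features

The target is a linear diarylheptanoid. A 4-hydroxy-3-methoxyphenyl (guaiacyl) ring on C1 and a 4-hydroxyphenyl ring on C7 are joined by a seven-carbon chain, and the two benzene rings are the only rings. The chain carries an E C1=C2 alkene conjugated to a β-diketone at C3/C5 (drawn as the C3 enol), a methylene at C6 and a secondary benzylic carbinol at C7. C7 is the only stereocentre and is (S), so there is no neighbouring stereocentre and only absolute control is needed.

The fragile groups are these. The C5 ketone and C7 hydroxyl form an aldol unit that loses water by E1cB under base to give the achiral, fully conjugated curcuminoid. The C7 carbinol is para to a phenol and can ionise under acid, which would racemise it. The δ-hydroxy-β-diketone cyclodehydrates under acid to a 2,3-dihydro-4-pyranone.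

The real difficulty is therefore to place one benzylic C–O stereocentre two carbons from an acidic 1,3-dicarbonyl unit and then reach the free compound without strong base, strong acid or heat.

The key step uses the 1,3,5-oxygenation of C3–C7. Atoms C3, C4, C5, C6, C7 and the C7 oxygen are the six ring atoms of a 4-pyranone. The ring oxygen bridges C3 and C7, C5 is the carbonyl carbon, and C7 is the unsubstituted ring carbon C6, β to the carbonyl. Only two of the three chain oxygens are stored in that ring: the ring oxygen becomes the C7 hydroxyl and the carbonyl stays at C5, while the C3 oxygen has to come from water when the ring is opened.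

## Logic of the disconnections

13 ⇒ 12. The three O–Si bonds are cut. The two phenols must be masked for the enolate and palladium chemistry, and the C7 oxygen must be masked for the step before. One fluoride treatment removes all three silyl groups, so the masking costs a single step. The forward step must be nearly neutral so that C7 neither eliminates nor ionises.

12 ⇒ 11. The C3–O bond of the diketone is exchanged for a C3–N bond, which takes the diketone back to a vinylogous amide. The reason is that the vinylogous amide is what a ring opening with an amine delivers. The forward hydrolysis needs an iminium ion at C3 that only water can reach. With a free C7 hydroxyl the ion would be trapped intramolecularly and the ring of 9 would simply re-form, so the plan keeps that oxygen silylated at this stage.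

11 ⇒ 9 (through 10). The C3–N bond and the C7 O–Si bond are cut and the C7 oxygen is reconnected to C3. This closes the six-membered vinylogous ester and removes the open-chain aldol unit. All functionality of C3–C7 is then held in one ring with the stereocentre as a ring C–O carbon. The forward step must cleave O–C3 by addition–elimination and must not cleave O–C7 by E1cB, which calls for a nucleophilic, weakly basic medium and immediate capping of the liberated hydroxyl.

9 ⇒ 7 + 8. The C7–aryl bond is cut. This removes the only stereocentre and divides the molecule into a flat, achiral heteroaromatic acceptor and a commercial boronic acid. The forward step must deliver the aryl group to one face of the unsubstituted ring carbon, must not touch the substituted ring carbon or the styryl alkene, and must run under conditions that leave aryl silyl ethers intact.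

7 ⇒ 6. The ring O–C bond at the unsubstituted carbon is cut and methanol is added back. This gives an open 1,3-diketone that carries a β-methoxy enone, whose enol oxygen is placed for a 6-endo addition–elimination. The forward step needs only catalytic acid.

6 ⇒ 3 + 4 (through 5). The C3–C4 bond is cut, which is a Claisen-type acylation of a methyl ketone enolate. It divides the pyranone precursor into the complete C1–C3 arylpropenoyl unit and a four-carbon unit that already holds C4–C7 at the right oxidation level. The forward step needs C-acylation and a second equivalent of enolate to absorb the acidic product.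

3 ⇒ 2 ⇒ 1. The C–Cl bond and then both O–Si bonds are cut. Exhaustive silylation followed by direct conversion of the silyl ester into the acid chloride avoids a separate selective hydrolysis and keeps the medium free of hydrogen chloride.

## Other disconnections considered

Alternative 1: The cut is C3–C4, between the (S)-β-keto acid A1 and the silylated feruloyl imidazolide A2. In the forward step the magnesium chelate of A1 (MgCl2, Et3N) would be C-acylated by A2 and would then lose CO2 to give A3, which is identical with 12.
- In favour: the route is convergent. The stereocentre would be set in a small fragment by a well-established enantioselective reduction or aldol reaction, and on this point of precedent it is better than the chosen plan. No ring is ever formed, so the ring opening and hydrolysis (steps 6 and 7) would not be needed, which is also better.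
- Against: A1 is a β-keto acid that can decarboxylate before it is acylated, and it is also a β-silyloxy ketone that can lose silanol under the amine and magnesium enolate conditions. Acylation of a keto acid chelate by a conjugated acyl donor is less secure than the malonate half-ester case, and O-acylation or conjugate addition may compete.
- Comparison: A1 would need about five steps, so the total would be about nine operations with a longest linear sequence of about seven, against eight and eight. The count is equal and the convergence is better. The final deprotection and its risks are the same, because A3 and 12 are one compound. The chosen plan keeps its advantage only in making the stereocentre catalytically in a single late step from achiral material.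

Alternative 2: The cut is C5–C6, between the racemic enynol A4 and the (R)-aryl oxirane A5. In the forward step the alkoxide–acetylide dianion of A4 (two equivalents of n-BuLi) would open A5 at its CH2 carbon to give the diol A6. Oxidation at C3, hydration of the ynone and desilylation would follow.
- In favour: the configuration of A5 would come from reliable enantioselective chemistry, which is better on precedent. The alkyne is a sturdy masked diketone, and the C3 epimers are harmless because C3 is oxidised.
- Against: acetylide openings of epoxides usually need a boron Lewis acid. With an electron-rich aryl oxirane, that would direct attack to the benzylic carbon or cause rearrangement; without it the strongly basic dianion would be sluggish. The C3 alcohol must then be oxidised beside the benzylic C7 alcohol, or C7 must be protected first. A δ-hydroxy ynone is also expected to close by oxa-Michael addition to the ring system of 9, so this route may arrive at the very ring that the chosen plan has to open.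
- Comparison: mechanistically it exchanges one uncertain catalytic step for several chemoselectivity problems. In step economy it is worse, at roughly eleven operations with a longest linear sequence of about eight. It is equal or better only in the source of the stereocentre.

Alternative 3: The cut is C2–C3, between the (E)-alkenyl bromide A7 and the (S)-methoxy dihydropyranone lactone A8. In the forward step A7 would be lithiated with t-BuLi and transmetalated with CeCl3, the organocerium would add to the lactone carbonyl, and dilute acid would open the lactol and hydrolyse the methyl enol ether to give A9.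
- In favour: A8 belongs to a lactone class that a catalytic enantioselective hetero-Diels–Alder reaction can deliver in one step, so the stereocentre rests on known chemistry. The key step would deliver the whole skeleton at the correct oxidation level, and A9 has only two aryl silyl ethers, so its deprotection would be milder than that of 12. At about six operations this is the shortest plan, and on step economy and ease of the final deprotection it is better.
- Against: A8 is a vinylogous carbonate and therefore a poor carbonyl electrophile. The organometallic may deprotonate the ring CH2 instead, and the dienolate can expel the benzylic carboxylate by E1cB with loss of the stereocentre. Conjugate addition–elimination at the methoxy-bearing carbon and over-addition to the released enone are also possible. On acid work-up the tertiary lactol can ionise and lose methanol, which would give the ring skeleton of 9 with a free hydroxyl and no chance of trapping.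
- Comparison: it is better on length and on precedent for the stereocentre. It is worse on the number of competing pathways in its key step, which uses a strongly basic reagent on a base-sensitive lactone, whereas the chosen key step runs in a nearly neutral aqueous medium.

Key step: step 5

Assumption: the enol double bond of the β-diketone is a tautomer depiction and not a stereochemical element (the compound should exist as the chelated cis-enol in equilibrium with the diketo form), so the line notation of the target is kept as written.

## Route

Step 1
Reactants: 1 ferulic acid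
Product: 2 tert-butyldimethylsilyl (E)-3-[4-(tert-butyldimethylsilyloxy)-3-methoxyphenyl]prop-2-enoate
Conditions: TBSCl (2.4 equiv), imidazole (5 equiv), DMF, rt
Reagents that add atoms: tert-butyldimethylsilyl chloride, CC(C)(C)[Si](C)(C)Cl
Why: Imidazole-promoted silylation of the phenol and the carboxylic acid; silylating both is deliberate, because the silyl ester is the substrate of the next step and no selective hydrolysis is needed.

Step 2
Reactants: 2 tert-butyldimethylsilyl (E)-3-[4-(tert-butyldimethylsilyloxy)-3-methoxyphenyl]prop-2-enoate
Product: 3 (E)-3-[4-(tert-butyldimethylsilyloxy)-3-methoxyphenyl]prop-2-enoyl chloride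
Conditions: (COCl)2 (1.3 equiv), DMF (cat.), CH2Cl2, 0 °C → rt; volatiles removed
Reagents that add atoms: oxalyl chloride, ClC(=O)C(=O)Cl
Why: Silyl esters are converted into acid chlorides by oxalyl chloride through the Vilsmeier-type chloroiminium species, with loss of the silyl chloride, CO and CO2; no hydrogen chloride is formed, so the aryl silyl ether should survive.

Step 3
Reactants: 3 (E)-3-[4-(tert-butyldimethylsilyloxy)-3-methoxyphenyl]prop-2-enoyl chloride; 4 (E)-4-methoxybut-3-en-2-one
Product: 6 (1E,6E)-1-methoxy-7-[4-(tert-butyldimethylsilyloxy)-3-methoxyphenyl]hepta-1,6-diene-3,5-dione, via lithium enolate 5 (not isolated)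
Conditions: 4 (2.2 equiv), LiN(SiMe3)2 (2.2 equiv), THF, −78 °C; then 3 (1.0 equiv), −78 °C; aq. NH4Cl
Reagents that add atoms: none
Why: Claisen-type C-acylation of the kinetic lithium enolate of a methyl ketone by an acid chloride, forming the C3–C4 bond; the second equivalent of enolate deprotonates the more acidic β-diketone as it forms. The acid chloride has no α-hydrogen that could give a ketene.

Step 4
Reactants: 6 (1E,6E)-1-methoxy-7-[4-(tert-butyldimethylsilyloxy)-3-methoxyphenyl]hepta-1,6-diene-3,5-dione
Product: 7 2-[(E)-4-(tert-butyldimethylsilyloxy)-3-methoxystyryl]-4H-pyran-4-one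
Conditions: CF3CO2H (0.3 equiv), toluene, rt
Reagents that add atoms: none
Why: Acid-catalysed 6-endo oxa-Michael addition of the enol oxygen to the β-methoxy enone, followed by loss of methanol, gives the 4-pyranone; aryl silyl ethers tolerate catalytic trifluoroacetic acid in an aprotic solvent.

Step 5
Reactants: 7 2-[(E)-4-(tert-butyldimethylsilyloxy)-3-methoxystyryl]-4H-pyran-4-one; 8 4-(tert-butyldimethylsilyloxy)phenylboronic acid
Product: 9 (S)-2-[4-(tert-butyldimethylsilyloxy)phenyl]-6-[(E)-4-(tert-butyldimethylsilyloxy)-3-methoxystyryl]-2,3-dihydro-4H-pyran-4-one
Conditions: 8 (1.6 equiv), Pd(OCOCF3)2 (5–10 mol %), (R)-4-tert-butyl-2-(pyridin-2-yl)-4,5-dihydrooxazole [(R)-t-BuPyOx] (6–12 mol %), NH4PF6 (30 mol %), H2O (5 equiv), ClCH2CH2Cl, 40–60 °C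
Reagents that add atoms: none
Why: Proposed new method: the closest known reaction type is the enantioselective conjugate addition of arylboronic acids to chromones and cyclic enones under cationic divalent palladium with pyridinooxazoline ligands, which has not been shown on a monocyclic 4-pyranone bearing an alkenyl group. The aryl group of 8 should transmetalate to the ligated palladium cation, the cis-disubstituted C5=C6 bond of 7 should coordinate and insert so that the aryl group goes to C6 (chain C7) and palladium to C5, and water should protonate the palladium enolate and return the divalent catalyst without any redox change. No ring is closed and the only new skeletal bond is C7–aryl. The stereocentre is controlled by the ligand, whose tert-butyl group differentiates the two faces of the bound enone during insertion; transposing the facial model of six-membered cyclic enones predicts that the (R)-ligand gives (S)-9, and the mirror-image ligand is used if the sense proves opposite. Site selectivity is needed over C2, which is blocked by the styryl substituent, and over the styryl alkene, which is a trans-disubstituted acyclic alkene made electron-rich by its donor aryl group and should bind the crowded cation less well. β-Hydride elimination to an aryl pyranone is disfavoured because after syn insertion the remaining hydrogen on C6 is anti to palladium. A second arylation of 9 is held back by its fully substituted β-carbon and by the small excess of 8. The remaining risk is the lower electrophilicity of 7 compared with a chromone.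

Step 6
Reactants: 9 (S)-2-[4-(tert-butyldimethylsilyloxy)phenyl]-6-[(E)-4-(tert-butyldimethylsilyloxy)-3-methoxystyryl]-2,3-dihydro-4H-pyran-4-one
Product: 11 (S,4E,6E)-1-(tert-butyldimethylsilyloxy)-1-[4-(tert-butyldimethylsilyloxy)phenyl]-7-[4-(tert-butyldimethylsilyloxy)-3-methoxyphenyl]-5-(pyrrolidin-1-yl)hepta-4,6-dien-3-one, via hydroxy enaminone 10 (not isolated)
Conditions: pyrrolidine (3 equiv), AcOH (1 equiv), THF, 0 °C → rt; concentrate; then TBSCl (2.5 equiv), imidazole (5 equiv), DMF, rt
Reagents that add atoms: pyrrolidine, C1CCNC1; tert-butyldimethylsilyl chloride, CC(C)(C)[Si](C)(C)Cl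
Why: Conjugate addition–elimination of a secondary amine at the β-carbon of the cyclic vinylogous ester cleaves O–C3 and gives the more stabilised vinylogous amide, leaving the C7–O bond and its configuration untouched; the acetic acid lowers the free-base concentration that could trigger E1cB cleavage of C7–O. The liberated C7 hydroxyl is silylated at once so that it cannot close back onto C3 during hydrolysis, and any phenol uncovered by the amine is re-silylated at the same time.

Step 7
Reactants: 11 (S,4E,6E)-1-(tert-butyldimethylsilyloxy)-1-[4-(tert-butyldimethylsilyloxy)phenyl]-7-[4-(tert-butyldimethylsilyloxy)-3-methoxyphenyl]-5-(pyrrolidin-1-yl)hepta-4,6-dien-3-one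
Product: 12 (S,1E)-7-(tert-butyldimethylsilyloxy)-1-[4-(tert-butyldimethylsilyloxy)-3-methoxyphenyl]-7-[4-(tert-butyldimethylsilyloxy)phenyl]hept-1-ene-3,5-dione (C3 enol)
Conditions: 0.5 M aq. (CO2H)2, THF, rt
Reagents that add atoms: water, O
Why: Acid-catalysed hydrolysis of a tertiary enaminone through C-protonation to the iminium ion and addition of water, which supplies the C3 oxygen; with the C7 oxygen capped, the intramolecular return to 9 is blocked. Aryl and secondary alkyl tert-butyldimethylsilyl ethers should tolerate dilute oxalic acid.

Step 8
Reactants: 12 (S,1E)-7-(tert-butyldimethylsilyloxy)-1-[4-(tert-butyldimethylsilyloxy)-3-methoxyphenyl]-7-[4-(tert-butyldimethylsilyloxy)phenyl]hept-1-ene-3,5-dione (C3 enol)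
Product: 13 (7S,1E)-3,7-dihydroxy-1-(4-hydroxy-3-methoxyphenyl)-7-(4-hydroxyphenyl)hepta-1,3-dien-5-one (CNP0206527.1)
Conditions: HF·pyridine, pyridine (excess), THF, 0 °C → rt
Reagents that add atoms: none
Why: Fluoride-mediated cleavage of the three silyl ethers; the excess pyridine keeps the medium nearly neutral, which should avoid base-induced β-elimination of the C7 oxygen and acid-induced ionisation at C7 or cyclodehydration. The stereocentre is not touched.

## Compound list

1 | ferulic acid | COc1cc(/C=C/C(=O)O)ccc1O | starting material
2 | tert-butyldimethylsilyl (E)-3-[4-(tert-butyldimethylsilyloxy)-3-methoxyphenyl]prop-2-enoate | COc1cc(/C=C/C(=O)O[Si](C)(C)C(C)(C)C)ccc1O[Si](C)(C)C(C)(C)C | intermediate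
3 | (E)-3-[4-(tert-butyldimethylsilyloxy)-3-methoxyphenyl]prop-2-enoyl chloride | COc1cc(/C=C/C(=O)Cl)ccc1O[Si](C)(C)C(C)(C)C | intermediate
4 | (E)-4-methoxybut-3-en-2-one | CO/C=C/C(C)=O | starting material
5 | lithium (E)-4-methoxybuta-1,3-dien-2-olate | [Li+].[O-]C(=C)/C=C/OC | intermediate (not isolated)
6 | (1E,6E)-1-methoxy-7-[4-(tert-butyldimethylsilyloxy)-3-methoxyphenyl]hepta-1,6-diene-3,5-dione | COc1cc(/C=C/C(=O)CC(=O)/C=C/OC)ccc1O[Si](C)(C)C(C)(C)C | intermediate
7 | 2-[(E)-4-(tert-butyldimethylsilyloxy)-3-methoxystyryl]-4H-pyran-4-one | COc1cc(/C=C/c2cc(=O)cco2)ccc1O[Si](C)(C)C(C)(C)C | intermediate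
8 | 4-(tert-butyldimethylsilyloxy)phenylboronic acid | CC(C)(C)[Si](C)(C)Oc1ccc(B(O)O)cc1 | starting material
9 | (S)-2-[4-(tert-butyldimethylsilyloxy)phenyl]-6-[(E)-4-(tert-butyldimethylsilyloxy)-3-methoxystyryl]-2,3-dihydro-4H-pyran-4-one | COc1cc(/C=C/C2=CC(=O)C[C@@H](c3ccc(O[Si](C)(C)C(C)(C)C)cc3)O2)ccc1O[Si](C)(C)C(C)(C)C | intermediate
10 | (S,4E,6E)-1-hydroxy-1-[4-(tert-butyldimethylsilyloxy)phenyl]-7-[4-(tert-butyldimethylsilyloxy)-3-methoxyphenyl]-5-(pyrrolidin-1-yl)hepta-4,6-dien-3-one | COc1cc(/C=C/C(N2CCCC2)=C\C(=O)C[C@H](O)c3ccc(O[Si](C)(C)C(C)(C)C)cc3)ccc1O[Si](C)(C)C(C)(C)C | intermediate (not isolated)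
11 | (S,4E,6E)-1-(tert-butyldimethylsilyloxy)-1-[4-(tert-butyldimethylsilyloxy)phenyl]-7-[4-(tert-butyldimethylsilyloxy)-3-methoxyphenyl]-5-(pyrrolidin-1-yl)hepta-4,6-dien-3-one | COc1cc(/C=C/C(N2CCCC2)=C\C(=O)C[C@H](O[Si](C)(C)C(C)(C)C)c3ccc(O[Si](C)(C)C(C)(C)C)cc3)ccc1O[Si](C)(C)C(C)(C)C | intermediate
12 | (S,1E)-7-(tert-butyldimethylsilyloxy)-1-[4-(tert-butyldimethylsilyloxy)-3-methoxyphenyl]-7-[4-(tert-butyldimethylsilyloxy)phenyl]hept-1-ene-3,5-dione (C3 enol) | COc1cc(/C=C/C(O)=C\C(=O)C[C@H](O[Si](C)(C)C(C)(C)C)c2ccc(O[Si](C)(C)C(C)(C)C)cc2)ccc1O[Si](C)(C)C(C)(C)C | intermediate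
13 | (7S,1E)-3,7-dihydroxy-1-(4-hydroxy-3-methoxyphenyl)-7-(4-hydroxyphenyl)hepta-1,3-dien-5-one (CNP0206527.1) | COc1cc(/C=C/C(O)=C\C(=O)C[C@H](O)c2ccc(O)cc2)ccc1O | target

## Step count and least certain steps

Total step count: 8. Longest linear sequence: 8 steps (1 to 13); 4 and 8 are purchased.

Step 5 (key step, proposed new method).
- What may go wrong: insertion of the pyranone alkene into the aryl–palladium bond may be much slower than for a chromone, because the monocyclic ring is a more electron-rich vinylogous ester and the donor styryl group deactivates it further. Protodeboronation and oxidative homocoupling of 8 would then use up the boronic acid, the catalyst would be reduced to zerovalent palladium, and whatever conversion remains may show poor facial selectivity. Reversible opening and re-closure of the ring of 9 under the Lewis-acidic conditions would erode the enantiomeric purity further.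
- Fallback (known chemistry; sets out from 3, returns at 13): the stereocentre is made by a catalytic enantioselective vinylogous Mukaiyama aldol addition instead.
  - 3 acylates the lithium enolate of acetone (two equivalents, LiN(SiMe3)2, THF, −78 °C) to give (E)-6-[4-(tert-butyldimethylsilyloxy)-3-methoxyphenyl]hex-5-ene-2,4-dione F1.
  - Double enol silylation (Me3SiCl/Et3N, then LiN(i-Pr)2/Me3SiCl) gives tert-butyl{4-[(1E,3Z)-3,5-bis(trimethylsilyloxy)hexa-1,3,5-trien-1-yl]-2-methoxyphenoxy}dimethylsilane F2.
  - F2 adds through its terminal CH2 to commercial 4-(tert-butyldimethylsilyloxy)benzaldehyde under Ti(OiPr)4 and the BINOL enantiomer chosen for (S). Buffered removal of the trimethylsilyl groups gives the bis(aryl silyl ether) of the target with free C7 hydroxyl F3.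
  - F3 is desilylated under the conditions of step 8 to 13.

Step 6.
- What may go wrong: the amine may act as a base and not as a nucleophile. Deprotonation at C6 followed by β-elimination of the C7 oxygen would open the ring on the wrong side and destroy the stereocentre. Partial loss of aryl silyl ethers is also possible but is repaired in the silylation.
- Fallback (sets out from 9, returns at 12): the ring is opened with a weakly basic α-nucleophile and the diketone is carried as an isoxazole.
  - NH2OH·HCl/NaOAc in aqueous ethanol should give (S)-1-[4-(tert-butyldimethylsilyloxy)phenyl]-2-{3-[(E)-4-(tert-butyldimethylsilyloxy)-3-methoxystyryl]isoxazol-5-yl}ethanol F4.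
  - TBSCl/imidazole gives 5-{(S)-2-(tert-butyldimethylsilyloxy)-2-[4-(tert-butyldimethylsilyloxy)phenyl]ethyl}-3-[(E)-4-(tert-butyldimethylsilyloxy)-3-methoxystyryl]isoxazole F5.
  - Mo(CO)6 in wet acetonitrile cleaves the N–O bond to (S,4Z,6E)-5-amino-1-(tert-butyldimethylsilyloxy)-1-[4-(tert-butyldimethylsilyloxy)phenyl]-7-[4-(tert-butyldimethylsilyloxy)-3-methoxyphenyl]hepta-4,6-dien-3-one F6.
  - Dilute aqueous oxalic acid hydrolyses F6 to 12.

Step 7.
- What may go wrong: the vinylogous amide is strongly stabilised, so its hydrolysis may be slower than acid-induced loss of the C7 silyl ether. The freed hydroxyl would then close back onto C3 and return the material to the ring of 9.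
- Fallback (sets out from 11, returns at 12): amine exchange of 11 with NH2OH·HCl in ethanol expels pyrrolidine and closes the isoxazole F5. F5 is carried through F6 to 12 as described for step 6. This detour adds no compound of its own (F0).

Step 8.
- What may go wrong: the hindered secondary benzylic silyl ether may need long exposure to the fluoride reagent. During that time C7 can ionise (which racemises it), water can be lost to give the conjugated dienone, or the hydroxy diketone can cyclodehydrate.
- Fallback (sets out from 10, returns at 13): the C7 oxygen is capped with a more labile group.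
  - 10 is silylated with triethylsilyl chloride and imidazole to (S,4E,6E)-1-[4-(tert-butyldimethylsilyloxy)phenyl]-7-[4-(tert-butyldimethylsilyloxy)-3-methoxyphenyl]-5-(pyrrolidin-1-yl)-1-(triethylsilyloxy)hepta-4,6-dien-3-one F7.
  - An AcOH/NaOAc buffer in aqueous THF hydrolyses the enaminone to (S,1E)-1-[4-(tert-butyldimethylsilyloxy)-3-methoxyphenyl]-7-[4-(tert-butyldimethylsilyloxy)phenyl]-7-(triethylsilyloxy)hept-1-ene-3,5-dione F8.
  - Et3N·3HF in THF at 0 °C should remove the triethylsilyl and aryl silyl groups quickly and give 13.

## Further compounds

F1 | step 5 | (E)-6-[4-(tert-butyldimethylsilyloxy)-3-methoxyphenyl]hex-5-ene-2,4-dione | COc1cc(/C=C/C(=O)CC(C)=O)ccc1O[Si](C)(C)C(C)(C)C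
F2 | step 5 | tert-butyl{4-[(1E,3Z)-3,5-bis(trimethylsilyloxy)hexa-1,3,5-trien-1-yl]-2-methoxyphenoxy}dimethylsilane | C=C(O[Si](C)(C)C)/C=C(O[Si](C)(C)C)/C=C/c1ccc(O[Si](C)(C)C(C)(C)C)c(OC)c1
F3 | step 5 | bis(aryl tert-butyldimethylsilyl) ether of the target with free C7 hydroxyl | COc1cc(/C=C/C(O)=C\C(=O)C[C@H](O)c2ccc(O[Si](C)(C)C(C)(C)C)cc2)ccc1O[Si](C)(C)C(C)(C)C
F4 | step 6 | (S)-1-[4-(tert-butyldimethylsilyloxy)phenyl]-2-{3-[(E)-4-(tert-butyldimethylsilyloxy)-3-methoxystyryl]isoxazol-5-yl}ethanol | COc1cc(/C=C/c2cc(C[C@H](O)c3ccc(O[Si](C)(C)C(C)(C)C)cc3)on2)ccc1O[Si](C)(C)C(C)(C)C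
F5 | step 6 | 5-{(S)-2-(tert-butyldimethylsilyloxy)-2-[4-(tert-butyldimethylsilyloxy)phenyl]ethyl}-3-[(E)-4-(tert-butyldimethylsilyloxy)-3-methoxystyryl]isoxazole | COc1cc(/C=C/c2cc(C[C@H](O[Si](C)(C)C(C)(C)C)c3ccc(O[Si](C)(C)C(C)(C)C)cc3)on2)ccc1O[Si](C)(C)C(C)(C)C
F6 | step 6 | (S,4Z,6E)-5-amino-1-(tert-butyldimethylsilyloxy)-1-[4-(tert-butyldimethylsilyloxy)phenyl]-7-[4-(tert-butyldimethylsilyloxy)-3-methoxyphenyl]hepta-4,6-dien-3-one | COc1cc(/C=C/C(N)=C/C(=O)C[C@H](O[Si](C)(C)C(C)(C)C)c2ccc(O[Si](C)(C)C(C)(C)C)cc2)ccc1O[Si](C)(C)C(C)(C)C
F0 | step 7 | none | none
F7 | step 8 | (S,4E,6E)-1-[4-(tert-butyldimethylsilyloxy)phenyl]-7-[4-(tert-butyldimethylsilyloxy)-3-methoxyphenyl]-5-(pyrrolidin-1-yl)-1-(triethylsilyloxy)hepta-4,6-dien-3-one | COc1cc(/C=C/C(N2CCCC2)=C\C(=O)C[C@H](O[Si](CC)(CC)CC)c3ccc(O[Si](C)(C)C(C)(C)C)cc3)ccc1O[Si](C)(C)C(C)(C)C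
F8 | step 8 | (S,1E)-1-[4-(tert-butyldimethylsilyloxy)-3-methoxyphenyl]-7-[4-(tert-butyldimethylsilyloxy)phenyl]-7-(triethylsilyloxy)hept-1-ene-3,5-dione (C3 enol) | COc1cc(/C=C/C(O)=C\C(=O)C[C@H](O[Si](CC)(CC)CC)c2ccc(O[Si](C)(C)C(C)(C)C)cc2)ccc1O[Si](C)(C)C(C)(C)C
A1 | alternative 1 | (S)-5-(tert-butyldimethylsilyloxy)-5-[4-(tert-butyldimethylsilyloxy)phenyl]-3-oxopentanoic acid | OC(=O)CC(=O)C[C@H](O[Si](C)(C)C(C)(C)C)c1ccc(O[Si](C)(C)C(C)(C)C)cc1
A2 | alternative 1 | 1-{(E)-3-[4-(tert-butyldimethylsilyloxy)-3-methoxyphenyl]prop-2-enoyl}imidazole | COc1cc(/C=C/C(=O)n2ccnc2)ccc1O[Si](C)(C)C(C)(C)C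
A3 | alternative 1 | tris(tert-butyldimethylsilyl) ether of the target (identical with 12) | COc1cc(/C=C/C(O)=C\C(=O)C[C@H](O[Si](C)(C)C(C)(C)C)c2ccc(O[Si](C)(C)C(C)(C)C)cc2)ccc1O[Si](C)(C)C(C)(C)C
A4 | alternative 2 | (E)-1-[4-(tert-butyldimethylsilyloxy)-3-methoxyphenyl]pent-1-en-4-yn-3-ol (racemic) | COc1cc(/C=C/C(O)C#C)ccc1O[Si](C)(C)C(C)(C)C
A5 | alternative 2 | (R)-2-[4-(tert-butyldimethylsilyloxy)phenyl]oxirane | C1[C@H](O1)c2ccc(O[Si](C)(C)C(C)(C)C)cc2
A6 | alternative 2 | (7S,E)-1-[4-(tert-butyldimethylsilyloxy)-3-methoxyphenyl]-7-[4-(tert-butyldimethylsilyloxy)phenyl]hept-1-en-4-yne-3,7-diol (C3 epimers) | COc1cc(/C=C/C(O)C#CC[C@H](O)c2ccc(O[Si](C)(C)C(C)(C)C)cc2)ccc1O[Si](C)(C)C(C)(C)C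
A7 | alternative 3 | (E)-[4-(2-bromovinyl)-2-methoxyphenoxy](tert-butyl)dimethylsilane | COc1cc(/C=C/Br)ccc1O[Si](C)(C)C(C)(C)C
A8 | alternative 3 | (S)-6-[4-(tert-butyldimethylsilyloxy)phenyl]-4-methoxy-5,6-dihydro-2H-pyran-2-one | COC1=CC(=O)O[C@H](c2ccc(O[Si](C)(C)C(C)(C)C)cc2)C1
A9 | alternative 3 | bis(aryl tert-butyldimethylsilyl) ether of the target with free C7 hydroxyl | COc1cc(/C=C/C(O)=C\C(=O)C[C@H](O)c2ccc(O[Si](C)(C)C(C)(C)C)cc2)ccc1O[Si](C)(C)C(C)(C)C
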